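Oak is charged with less coupling partner than left-handed substrate, alder with more, so in oak the partner is the limiting reagent.

| setting | amber | grey | oak | alder |
|---|---|---|---|---|
| left-handed substrate | 0.10 M | 0.10 M | 0.10 M | 0.10 M |
| right-handed substrate | 0.10 M | 0.10 M | 0.10 M | 0.10 M |
| coupling partner | 0.041 M | 0.20 M | 0.0600 M | 0.250 M |
| precatalyst | 0.23 mM | 0.23 mM | 0.23 mM | 0.23 mM |
| remark | run made earlier | run made earlier |  |  |
| time |  |  | 3.0 h | 3.0 h |

- amber (time / min: right-handed substrate / %, left-handed substrate / %, left-handed product / %): 12.0: 50, 49, 0; 30.0: 45, 48, 1; 60.0: 46, 42, 1; 90.0: 48, 41, 7
- grey (time / min: right-handed substrate / %, left-handed substrate / %, left-handed product / %): 8.00: 50, 49, 5; 15.0: 50, 42, 12; 40.0: 52, 19, 26; 90.0: 50, 3, 50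

(scatter of a reading: 2 percentage points)

- catalyst is single-handed; left-handed substrate and right-handed substrate are mirror images of each other, charged as a racemate, each of them at the stated concentration
- candidate steps: coupling partner + catalyst + right-handed substrate -> catalyst + right-handed product; coupling partner + precatalyst -> catalyst + spent reagent; left-handed substrate <-> right-handed substrate; coupling partner + catalyst + left-handed substrate -> catalyst + left-handed product; coupling partner <-> dormant form
- an excess is the difference of the two amounts in percent of their sum
- an excess is below zero if the other one leads

- the flask that ends with the higher excess of right-handed substrate over left-handed substrate among what is left of the two, or "neither" when 2 percentage points or less lies between them (oak / alder / neither)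
- excess of right-handed substrate over left-handed substrate among what is left of the two at the end, oak
- excess of right-handed substrate over left-handed substrate among what is left of the two at the end, alder

Climb the time scales of the readings, fastest first. The left-handed substrate in grey stands lowest: it falls from 42% to 19% between 15.0 min and 40.0 min, a half-life read as 21.8 min. Next comes the wait for product in amber, which has less partner and still reads 1% of left-handed product at 60.0 min, inside the scatter of 2 percentage points, a wait longer than that half-life. The right-handed substrate in grey sits on the slowest rung, reading 50% at 90.0 min, just as it read 50% at 8.00 min.

So follow one partner molecule: in these runs it takes a left-handed substrate and is gone. For oak that gives a budget ceiling of 42.9%, the excess left when the whole partner charge b has removed left-handed substrate from a charge c of each hand, b/(2c − b), for b below c. My reckoning puts oak under that ceiling, since it starts with less partner than grey and its coupling slows as that partner falls. Alder has 2.50 times the partner its left-handed substrate needs, so there the clock counts instead. Its 3.0 h is 8.24 of grey's half-lives, which leaves an excess of 99.3% if the right-handed substrate stands still.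

The forecast says alder, with 33% for oak and 99% for alder, and adds of oak: “Amber ran slightly under the model, so the true value may be a little lower.”

The flasks give alder, with 27.9% for oak and 97.6% for alder.

    coupling partner + catalyst + right-handed substrate → catalyst + right-handed product (k = 23.0 /M²/min)
    coupling partner + precatalyst → catalyst + spent reagent (k = 0.160 /M/min)
    left-handed substrate ⇌ right-handed substrate (k = 7.90 × 10⁻⁴ /min)
    coupling partner + catalyst + left-handed substrate → catalyst + left-handed product (k = 4000 /M²/min)
    coupling partner ⇌ dormant form (K = 0.760, k = 0.310 /min)

Oak ends at 0.650 of its ceiling, 5.1 points under the forecast. Partner passes into dormant form with a half-life of 2.2 min (forward rate alone), shorter than the flask's 3.0 h, and at 3.00 h oak holds 0.00444 M of dormant form beside 9.5% of its partner charge still free, with a turnover to left-handed product of 24.7% where the ceiling asks 30.0%. A flask charged like alder but with 0.062 M of partner has a ceiling of 44.9% and ends at 29.2%, which is 0.650 of it.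

The runs come from a simulation for an exercise, and the scatter is random.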